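**Retrosynthetic overview**

Numbering used: ring A = C1(CH3)–C2–C3–C4(OH)(i-Pr)–C5(H); ring B = C1–C5–C6(O-aroyl)–C7–C8(CH3)–C9–C10, with the epoxide on C8/C9 (α face, like O6; C1-methyl and C4-OH are β, H5 is α).
Late stage: aroyl ester on O6 and hydrogenation of C2=C3; ring A is closed by ring-closing metathesis of a C1-propenyl and a C4-vinyl group; the C8/C9 epoxide comes from epoxidation directed by the C6 hydroxyl.
Key disconnection: the array C4(OH)–C5(H)–C6(O), in which C5 of ring B also carries the quaternary C1, is the retron of a 2,3-epoxy-alcohol semipinacol shift. C1 moves from C6 to C5, so the seven-membered ring B arises from a cyclohexenol by one-carbon enlargement, with hydride transfer to C6 in the same flask and convergence of both carbinol epimers.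
The cyclohexenol comes from an α-quaternary β,γ-cyclohexenone (asymmetric allylation of a Birch-derived silyl dienol ether) and a (Z)-iodoalkenol (carbomagnesiation of propargyl alcohol); the oxirane is set by catalyst control.
Ring order: six-membered ring B (from the arene) → seven-membered ring B (step 8) → ring A (step 12).

Key step: step 8

Assumption: in step 7 the enantiomer of the bishydroxamic acid ligand is the one that delivers oxygen to the face giving the (2R,3S)-oxirane.

**Route**

Step 1
Reactants: 1 2,5-dimethylphenol
Product: 2 tert-butyl(2,5-dimethylphenoxy)dimethylsilane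
Conditions: TBSCl, imidazole, DMF, rt
Reagents that add atoms: tert-butyldimethylsilyl chloride, CC(C)(C)[Si](C)(C)Cl
Why: Imidazole-assisted silylation of the phenol gives an aryl silyl ether that should survive dissolving-metal reduction and later serve as a regiodefined enolate source.

Step 2
Reactants: 2 tert-butyl(2,5-dimethylphenoxy)dimethylsilane
Product: 3 tert-butyl[(2,5-dimethylcyclohexa-1,4-dien-1-yl)oxy]dimethylsilane
Conditions: Li, liquid NH3, THF, t-BuOH, −78 to −33 °C; NH4Cl
Reagents that add atoms: none
Why: Birch reduction should protonate the two unsubstituted ring positions flanked by donors, so that oxygen and both methyl groups stay on double bonds and the silyl enol ether is fixed on the methyl-bearing carbon (future C6=C1).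

Step 3
Reactants: 3 tert-butyl[(2,5-dimethylcyclohexa-1,4-dien-1-yl)oxy]dimethylsilane
Product: 4 (2R)-2,5-dimethyl-2-(prop-2-en-1-yl)cyclohex-4-en-1-one
Conditions: Pd2(dba)3 (2.5 mol%), (S)-t-BuPHOX (6 mol%), diallyl carbonate, Bu4N[Ph3SiF2] (35 mol%), THF, 25 °C
Reagents that add atoms: diallyl carbonate, C=CCOC(=O)OCC=C
Why: Enantioselective Tsuji–Trost allylation of a silyl enol ether (fluoride-initiated) should alkylate the regiodefined tetrasubstituted enolate within the chiral Pd–allyl–PHOX complex and set the quaternary centre C1 in the same spatial sense as (S)-2-allyl-2-methylcyclohexanone (descriptor R here because of the ring alkene).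

Step 4
Reactants: 4 (2R)-2,5-dimethyl-2-(prop-2-en-1-yl)cyclohex-4-en-1-one
Product: 5 (2S)-2,5-dimethyl-2-[(1E)-prop-1-en-1-yl]cyclohex-4-en-1-one
Conditions: [Ir(cod)(PMePh2)2]PF6 (2 mol%, pre-activated with H2), THF, rt
Reagents that add atoms: none
Why: Iridium-hydride alkene isomerisation should move only the monosubstituted double bond by one position to the (E)-propenyl group needed for the later five-membered ring closure, leaving the trisubstituted ring alkene and C1 untouched.

Step 5
Reactants: 6 prop-2-yn-1-ol
Product: 8 (2Z)-3-iodo-2-(propan-2-yl)prop-2-en-1-ol, via alkenylmagnesium chelate 7 (not isolated)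
Conditions: i-PrMgCl (2.5 equiv), CuI (10 mol%), THF, −10 °C to rt; then I2, −40 °C
Reagents that add atoms: isopropylmagnesium chloride, CC(C)[Mg]Cl; iodine, II
Why: Copper-catalysed anti-carbomagnesiation of the propargylic alkoxide should place isopropyl on the internal carbon and magnesium cis to CH2O in a five-membered chelate, and iodinolysis with retention gives the (Z)-iodide.

Step 6
Reactants: 8 (2Z)-3-iodo-2-(propan-2-yl)prop-2-en-1-ol; 5 (2S)-2,5-dimethyl-2-[(1E)-prop-1-en-1-yl]cyclohex-4-en-1-one
Product: 10 (2S)-1-[(1Z)-3-hydroxy-2-(propan-2-yl)prop-1-en-1-yl]-2,5-dimethyl-2-[(1E)-prop-1-en-1-yl]cyclohex-4-en-1-ol (both C1 epimers), via dilithio alkenyl alkoxide 9 (not isolated)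
Conditions: 8, n-BuLi (1 equiv) then t-BuLi (2 equiv), Et2O, −78 °C; added to 5 pre-stirred with CeCl3, THF, −78 °C
Reagents that add atoms: none
Why: Iodine–lithium exchange with retention of alkene geometry followed by 1,2-addition to the CeCl3-activated, enolisable ketone (organocerium-type addition) should give the tertiary allylic alcohol; the new carbinol centre (C6) is formed without control, which steps 7 and 8 tolerate.

Step 7
Reactants: 10 (2S)-1-[(1Z)-3-hydroxy-2-(propan-2-yl)prop-1-en-1-yl]-2,5-dimethyl-2-[(1E)-prop-1-en-1-yl]cyclohex-4-en-1-ol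
Product: 11 (2S)-1-[(2R,3S)-3-(hydroxymethyl)-3-(propan-2-yl)oxiran-2-yl]-2,5-dimethyl-2-[(1E)-prop-1-en-1-yl]cyclohex-4-en-1-ol (both C1 epimers)
Conditions: VO(OiPr)3 (2 mol%), trans-N,N′-dihydroxy-N,N′-bis(diphenylacetyl)cyclohexane-1,2-diamine (4 mol%, enantiomer chosen for the drawn oxirane), 70% aq. TBHP, CH2Cl2, 0 °C
Reagents that add atoms: tert-butyl hydroperoxide, CC(C)(C)OO
Why: Hydroxyl-directed asymmetric epoxidation with a vanadium bishydroxamate catalyst should be chemoselective for the side-chain alkene (bound through the primary allylic alkoxide) and set both oxirane centres (future C5 and C4) by ligand control, independent of the carbinol centre, syn addition keeping C6 and CH2OH cis.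

Step 8
Reactants: 11 (2S)-1-[(2R,3S)-3-(hydroxymethyl)-3-(propan-2-yl)oxiran-2-yl]-2,5-dimethyl-2-[(1E)-prop-1-en-1-yl]cyclohex-4-en-1-ol
Product: 13 (1S,6S,7S)-7-[(2R)-1,2-dihydroxy-3-methylbutan-2-yl]-3,6-dimethyl-6-[(1E)-prop-1-en-1-yl]cyclohept-3-en-1-ol, via ring-enlarged ketone 12 (not isolated)
Conditions: Al(OiPr)3 (3 equiv), i-PrOH/toluene, 80 °C; aqueous potassium sodium tartrate (KNaC4H4O6)
Reagents that add atoms: none
Why: Both hydroxyls become aluminium alkoxides, the C6–O–Al unit chelates the oxirane oxygen, and cleavage of the C5–O bond is accompanied by a suprafacial 1,2-shift of the fully substituted ring carbon C1 from C6 to C5 (semipinacol rearrangement of a 2,3-epoxy alcohol), which enlarges ring B from six to seven atoms and leaves a C6 ketone whose C4-bound aluminium then passes hydride from an isopropoxide ligand to C6 through a six-membered Meerwein–Ponndorf–Verley transition state. The closest known reaction type is the Al(OiPr)3-mediated tandem semipinacol rearrangement/Meerwein–Ponndorf–Verley reduction of tertiary α-hydroxy epoxides to 1,3-diols. No ring is closed by cyclisation: ring B is enlarged by bond migration (C1–C6 broken, C1–C5 formed) and ring A is closed later. C5 is set by inversion at the oxirane carbon (C1 enters anti to the leaving oxygen, with retention in C1), C4 keeps the oxirane configuration from step 7, and C6 is set by intramolecular hydride delivery to the ketone face on the side of the C4 side chain (H cis to C4, hydroxyl trans). The step needs C5–O rather than C4–O cleavage and migration of C1 rather than C7; the first should be secured by the chelate and the alkoxide push from C6, the second by the higher migratory aptitude of the quaternary carbon, which rotation about C5–C6 can place antiperiplanar in either carbinol epimer. Because C6 becomes trigonal, both epimers of 11 should converge on the same ketone and the same triol.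

Step 9
Reactants: 13 (1S,6S,7S)-7-[(2R)-1,2-dihydroxy-3-methylbutan-2-yl]-3,6-dimethyl-6-[(1E)-prop-1-en-1-yl]cyclohept-3-en-1-ol
Product: 14 epoxy triol (13 with its ring double bond epoxidised cis to the ring hydroxyl; 8α,9α-epoxide)
Conditions: VO(acac)2 (5 mol%), TBHP (decane), CH2Cl2, 0 °C to rt
Reagents that add atoms: tert-butyl hydroperoxide, CC(C)(C)OO
Why: Hydroxyl-directed epoxidation should deliver oxygen to the homoallylic trisubstituted ring alkene syn to the C6 hydroxyl (α face) and leave the more remote propenyl group.

Step 10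
Reactants: 14 epoxy triol
Product: 16 lactol (both anomers), via hydroxy aldehyde 15 (not isolated)
Conditions: [Cu(MeCN)4]OTf (5 mol%), 2,2′-bipyridine (5 mol%), TEMPO (5 mol%), N-methylimidazole (10 mol%), air, MeCN, rt; stopped when 14 is consumed
Reagents that add atoms: none
Why: Copper/nitroxyl aerobic alcohol oxidation is selective for the primary alcohol, the aldehyde is captured by the C6 hydroxyl as a trans-fused five-membered lactol, the sterically demanding TEMPO should oxidise this lactol (a secondary carbinol next to the fully substituted C4) only slowly, and no glycol cleavage of the neighbouring tertiary alcohol is expected.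

Step 11
Reactants: 16 lactol (both anomers)
Product: 17 vinyl diol (epoxy-cycloheptanol carrying the (3S)-3-hydroxy-4-methylpent-1-en-3-yl group on C5 and methyl and (E)-propenyl on C1)
Conditions: Ph3PCH3Br (5 equiv), KN(SiMe3)2 (4.8 equiv), THF, 0 °C to rt
Reagents that add atoms: methyltriphenylphosphonium bromide, C[P+](c1ccccc1)(c1ccccc1)c1ccccc1.[Br-]
Why: Wittig methylenation of a lactol, in which the excess ylide deprotonates the hemiacetal and traps its ring-opened carbonyl form, should give the C4 vinyl group and free the C6 hydroxyl without touching a stereocentre.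

Step 12
Reactants: 17 vinyl diol
Product: 18 8α,9α-epoxydauc-2-ene-4β,6α-diol (1β-methyl, 5α-H)
Conditions: second-generation Hoveyda–Grubbs catalyst (5 mol%), toluene, 80 °C
Reagents that add atoms: none
Why: Ring-closing metathesis of the alkenyl groups on C1 and C4 should close ring A as a cyclopentene (five-membered ring, helped by the two fully substituted carbons) with loss of propene.

Step 13
Reactants: 18 8α,9α-epoxydauc-2-ene-4β,6α-diol; 19 4-(benzyloxy)benzoyl chloride
Product: 20 8α,9α-epoxy-4β-hydroxydauc-2-en-6α-yl 4-(benzyloxy)benzoate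
Conditions: Et3N, DMAP (cat.), CH2Cl2, 0 °C to rt
Reagents that add atoms: none
Why: Nucleophile-catalysed acylation should take place only at the secondary C6 hydroxyl, the tertiary C4 hydroxyl being too hindered.

Step 14
Reactants: 20 8α,9α-epoxy-4β-hydroxydauc-2-en-6α-yl 4-(benzyloxy)benzoate
Product: 21 8α,9α-epoxy-4β-hydroxydaucan-6α-yl 4-hydroxybenzoate, (1R,4R,5S,6S,8R,9S)
Conditions: H2 (1 atm), Pd/C, EtOAc, rt
Reagents that add atoms: none
Why: Heterogeneous hydrogenation should saturate the only remaining C=C and cleave the benzyl ether by hydrogenolysis, leaving the trialkyl epoxide and the ester.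

**Compound list**

1 | 2,5-dimethylphenol | Cc1ccc(C)c(O)c1 | starting material
2 | tert-butyl(2,5-dimethylphenoxy)dimethylsilane | Cc1ccc(C)c(O[Si](C)(C)C(C)(C)C)c1 | intermediate
3 | tert-butyl[(2,5-dimethylcyclohexa-1,4-dien-1-yl)oxy]dimethylsilane | CC1=C(O[Si](C)(C)C(C)(C)C)CC(C)=CC1 | intermediate
4 | (2R)-2,5-dimethyl-2-(prop-2-en-1-yl)cyclohex-4-en-1-one | C=CC[C@]1(C)CC=C(C)CC1=O | intermediate
5 | (2S)-2,5-dimethyl-2-[(1E)-prop-1-en-1-yl]cyclohex-4-en-1-one | C/C=C/[C@]1(C)CC=C(C)CC1=O | intermediate
6 | prop-2-yn-1-ol | C#CCO | starting material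
7 | chloromagnesium (2Z)-3-(chloromagnesio)-2-(propan-2-yl)prop-2-en-1-olate | Cl[Mg]OC/C(C(C)C)=C\[Mg]Cl | intermediate
8 | (2Z)-3-iodo-2-(propan-2-yl)prop-2-en-1-ol | OC/C(C(C)C)=C\I | intermediate
9 | lithium (2Z)-3-lithio-2-(propan-2-yl)prop-2-en-1-olate | [Li]OC/C(C(C)C)=C\[Li] | intermediate
10 | (2S)-1-[(1Z)-3-hydroxy-2-(propan-2-yl)prop-1-en-1-yl]-2,5-dimethyl-2-[(1E)-prop-1-en-1-yl]cyclohex-4-en-1-ol, both C1 epimers | C/C=C/[C@]1(C)CC=C(C)CC1(O)/C=C(\CO)C(C)C | intermediate
11 | (2S)-1-[(2R,3S)-3-(hydroxymethyl)-3-(propan-2-yl)oxiran-2-yl]-2,5-dimethyl-2-[(1E)-prop-1-en-1-yl]cyclohex-4-en-1-ol, both C1 epimers | C/C=C/[C@]1(C)CC=C(C)CC1(O)[C@H]2O[C@]2(CO)C(C)C | intermediate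
12 | (6S,7R)-7-[(2R)-1,2-dihydroxy-3-methylbutan-2-yl]-3,6-dimethyl-6-[(1E)-prop-1-en-1-yl]cyclohept-3-en-1-one | C/C=C/[C@]1(C)CC=C(C)CC(=O)[C@H]1[C@@](O)(CO)C(C)C | intermediate
13 | (1S,6S,7S)-7-[(2R)-1,2-dihydroxy-3-methylbutan-2-yl]-3,6-dimethyl-6-[(1E)-prop-1-en-1-yl]cyclohept-3-en-1-ol | C/C=C/[C@]1(C)CC=C(C)C[C@H](O)[C@H]1[C@@](O)(CO)C(C)C | intermediate
14 | epoxy triol: 13 with the ring double bond epoxidised cis to the ring hydroxyl (8α,9α-epoxide) | C/C=C/[C@]1(C)C[C@@H]2O[C@]2(C)C[C@H](O)[C@H]1[C@@](O)(CO)C(C)C | intermediate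
15 | hydroxy aldehyde: 14 with CH2OH oxidised to CHO (open form of 16) | C/C=C/[C@]1(C)C[C@@H]2O[C@]2(C)C[C@H](O)[C@H]1[C@@](O)(C=O)C(C)C | intermediate
16 | lactol: cyclic hemiacetal of 15 with the ring hydroxyl, five-membered ring trans-fused to the seven-membered ring, both anomers | C/C=C/[C@]1(C)C[C@@H]2O[C@]2(C)C[C@@H]3OC(O)[C@@](O)(C(C)C)[C@H]31 | intermediate
17 | vinyl diol: epoxy-cycloheptanol with a (3S)-3-hydroxy-4-methylpent-1-en-3-yl group on C5 and methyl and (E)-propenyl on C1 | C/C=C/[C@]1(C)C[C@@H]2O[C@]2(C)C[C@H](O)[C@H]1[C@@](O)(C=C)C(C)C | intermediate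
18 | 8α,9α-epoxydauc-2-ene-4β,6α-diol (1β-methyl, 5α-H) | CC(C)[C@]1(O)C=C[C@]2(C)C[C@@H]3O[C@]3(C)C[C@H](O)[C@H]21 | intermediate
19 | 4-(benzyloxy)benzoyl chloride | O=C(Cl)c1ccc(OCc2ccccc2)cc1 | starting material
20 | 8α,9α-epoxy-4β-hydroxydauc-2-en-6α-yl 4-(benzyloxy)benzoate | CC(C)[C@]1(O)C=C[C@]2(C)C[C@@H]3O[C@]3(C)C[C@H](OC(=O)c3ccc(OCc4ccccc4)cc3)[C@H]21 | intermediate
21 | 8α,9α-epoxy-4β-hydroxydaucan-6α-yl 4-hydroxybenzoate, (1R,4R,5S,6S,8R,9S) | CC(C)[C@]1(O)CC[C@]2(C)C[C@@H]3O[C@]3(C)C[C@H](OC(=O)c3ccc(O)cc3)[C@H]21 | target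

**Count and risks**

Total steps: 14. Longest linear sequence: 13 (steps 1–4 and 6–14; step 5 makes the side-chain fragment).

Step 8 is the most likely to fail. The oxirane may open at the tertiary carbon C4 instead of C5 (hydride shift to an α-hydroxy ketone), C7 may migrate in one carbinol epimer, or the aluminium aldolate may lose its side chain by retro-aldol cleavage before hydride transfer. The fallback sets out from 11 and comes back at 13. The primary hydroxyl of 11 is silylated (TBSCl, imidazole) to the epoxy alcohol silyl ether F1. The rearrangement is then run on its own at low temperature under an external Lewis acid (BF3·OEt2, CH2Cl2, −78 °C; pinacol-type rearrangement of a 2,3-epoxy alcohol), which should give the ring-enlarged β-hydroxy ketone silyl ether F2. A separate hydroxyl-directed reduction (Me4NBH(OAc)3, MeCN/AcOH, −20 °C; Evans–Saksena reduction, hydride delivered from the C4 oxygen) gives the diol silyl ether F3, and Bu4NF then gives 13.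

Step 7 is the second risk. Ligand control may be poor on a Z-alkene that carries a fully substituted carbinol carbon, and the tertiary hydroxyl may direct the oxidant itself, against the ligand in one carbinol epimer. The fallback sets out from 10 and comes back at 11 and gives up catalyst control. With achiral VO(acac)2/TBHP each carbinol epimer of 10 should be epoxidised syn to its own tertiary hydroxyl under allylic 1,3-strain control. One epimer then gives 11 (as a single carbinol epimer) and the other gives the diastereomeric (2S,3R)-oxirane F4. The two are separated by chromatography and only 11 goes on, at the cost of about half of the material.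

Step 10 is the third risk. The oxidation may not stop at the lactol stage: the lactol may be oxidised further at a rate close to that of the hindered, neopentyl-type primary alcohol, so that a mixture of oxidation levels results. The fallback sets out from 14 and comes back at 16. Instead of being stopped halfway, the oxidation is driven to the higher level with the less hindered nitroxyl ABNO ([Cu(MeCN)4]OTf, 4,4′-dimethoxy-2,2′-bipyridine, ABNO, N-methylimidazole, air, MeCN, rt; aerobic oxidative lactonisation of a diol), which should give the trans-fused γ-lactone F5 (carbonyl carbon C3 bonded to O6, tertiary C4 hydroxyl free). Partial reduction with i-Bu2AlH (2.2 equiv, CH2Cl2, −78 °C; the first equivalent is consumed by the tertiary hydroxyl) should then stop at the aluminium acetal and give lactol 16 on work-up.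

**Further compounds**

F1 | step 8 | 11 as its primary tert-butyldimethylsilyl ether, both carbinol epimers | C/C=C/[C@]1(C)CC=C(C)CC1(O)[C@H]2O[C@]2(CO[Si](C)(C)C(C)(C)C)C(C)C
F2 | step 8 | ketone 12 as its primary tert-butyldimethylsilyl ether | C/C=C/[C@]1(C)CC=C(C)CC(=O)[C@H]1[C@@](O)(CO[Si](C)(C)C(C)(C)C)C(C)C
F3 | step 8 | triol 13 as its primary tert-butyldimethylsilyl ether | C/C=C/[C@]1(C)CC=C(C)C[C@H](O)[C@H]1[C@@](O)(CO[Si](C)(C)C(C)(C)C)C(C)C
F4 | step 7 | diastereomer of 11 with the (2S,3R)-oxirane, from the other carbinol epimer of 10 | C/C=C/[C@]1(C)CC=C(C)C[C@]1(O)[C@@H]2O[C@@]2(CO)C(C)C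
F5 | step 10 | γ-lactone corresponding to lactol 16, trans-fused to the seven-membered ring, tertiary α-hydroxyl free | C/C=C/[C@]1(C)C[C@@H]2O[C@]2(C)C[C@@H]3OC(=O)[C@@](O)(C(C)C)[C@H]31
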